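**Plan**

Locants used here: cyclopentanone C1 (C=O), C2 (CH on the cyclopropane), C3 (quaternary), C4 and C5 (CH2, C5 next to C1), benzylic C1′, side-chain carbonyl C3″.
Retrosynthetic cuts, in order: the two aryl–CHO bonds; C1=O and C3″=O rejoined as a C1–C3″ 1,2-diol (seven-membered ring), with the ring oxygen moved back from C1 to C4; C3–C1′ and C1′–isobutyl (o-quinone methide); C1–C2 together with C4–C5 (nickel [3+2] of an enoate with a tethered alkyne); the C1≡C5 unit from C3″ (Grignard), C2=C3 (Wittig) and the C=C of (+)-2-carene (ozonolysis).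
Forward order: the cyclopropane comes with the carene; the seven- and five-membered rings close together in step 4; the arene is attached in step 7; the seven-membered ring is opened again in step 11; the formyl groups come last.
Stereochemistry: both cyclopropane centres from (+)-2-carene; C2 from the cis-cyclopropane tether in step 4; C3 from attack on the enol ether face away from the cyclopropane-bearing ring fusion and C1′ from the endo [4+2] mode in step 7; the carbinol, C-methyl and epoxide epimer mixtures all converge (steps 5, 10, 11), and C2, α to the final ketone, already sits trans to the large C3 substituent.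
Enabling feature: C1 and C3″ hang on the two cis arms of the cyclopropane (C1 through C2, C3″ through two CH2), so a C1–C3″ bond closes a seven-membered ring cis-fused to the cyclopropane; the methyl ketone can therefore carry the two-carbon unit C1≡C5 as a tether that is cut later, while C2, C3 and C4 are the β-carbon, α-carbon and carboxyl carbon of an enoate grown from the carene aldehyde.

Key step: step 4

Assumption: 2,4-bis(benzyloxy)-6-hydroxybenzaldehyde is taken as a purchasable phloroglucinaldehyde derivative, and (+)-2-carene as the (1S,6R) enantiomer.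

**Route**

Step 1
Reactants: 1 (+)-2-carene, (1S,6R)-3,7,7-trimethylbicyclo[4.1.0]hept-2-ene
Product: 2 (1S,3R)-2,2-dimethyl-3-(3-oxobutyl)cyclopropane-1-carbaldehyde (cis)
Conditions: O3, CH2Cl2/MeOH, −78 °C; then Me2S, −78 °C to rt
Reagents that add atoms: ozone, [O-][O+]=O
Why: Ozonolysis with reductive work-up cleaves the only C=C and leaves both cyclopropane stereocentres untouched, so the cis keto aldehyde should form with the configuration of the terpene.

Step 2
Reactants: 2; 3 ethyl 2-(triphenylphosphoranylidene)propanoate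
Product: 4 ethyl (2E)-3-[cis-2,2-dimethyl-3-(3-oxobutyl)cyclopropyl]-2-methylprop-2-enoate (cyclopropane as in 2)
Conditions: CH2Cl2, rt
Reagents that add atoms: ethyl 2-(triphenylphosphoranylidene)propanoate 3, CCOC(=O)C(C)=P(c1ccccc1)(c1ccccc1)c1ccccc1
Why: Wittig olefination with a stabilised α-methyl ylide should react only at the aldehyde, leave the methyl ketone, give the E enoate and, being barely basic, not epimerise the cis cyclopropane.

Step 3
Reactants: 4; 5 ethynylmagnesium bromide
Product: 6 ethyl (2E)-3-[cis-3-(3-hydroxy-3-methylpent-4-yn-1-yl)-2,2-dimethylcyclopropyl]-2-methylprop-2-enoate (both carbinol epimers)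
Conditions: HC≡CMgBr (1.2 equiv), THF, −78 to −20 °C; then aq NH4Cl
Reagents that add atoms: ethynylmagnesium bromide 5, C#C[Mg]Br
Why: Grignard 1,2-addition should be chemoselective for the ketone over the hindered α-methyl enoate; the new carbinol centre is uncontrolled on purpose because it becomes the methyl ketone carbon again in step 11.

Step 4
Reactants: 6
Product: 7 4-hydroxy-1,1,4,7-tetramethyl-1,1a,2,3,4,7,7a,7b-octahydro-6H-cyclopropa[e]azulen-6-one (1a-H/7b-H cis, 7a-H anti to 7b-H; epimers at C4 and C7)
Conditions: Ni(COD)2 (20 mol%), PBu3 (40 mol%), Et3B (4 equiv), MeOH/THF, 0.01 M, 50 °C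
Reagents that add atoms: none
Why: Zerovalent nickel couples the enoate and the alkyne oxidatively (enoate β-carbon, future C2, to the internal alkyne carbon, future C1) to give a nickel enolate/alkenylnickel metallacycle; methanol protonates the enolate carbon (future C3), the alkenylnickel carbon (future C5) adds to the ester carbonyl (future C4) with loss of ethoxide, and Et3B returns divalent nickel to the zerovalent state. The closest known reaction type is the nickel-catalysed reductive [3+2] cycloaddition of enoates (or enals) with alkynes to cyclopent-2-enones (cyclopentenols). The seven-membered ring closes in the exo mode at both π systems (only the tethered alkyne carbon and the β-carbon enter the ring) and the five-membered ring closes by 5-exo-trig attack of the alkenyl carbon on the ester C=O. The new ring-fusion stereocentre (future C2) is controlled by the cis-cyclopropane: the vinylcyclopropane keeps its s-trans bisected conformation and the chain on the neighbouring cyclopropane carbon can deliver the alkyne only to the enoate face on its own side, which is the target configuration; the CH(CH3) centre forms as a mixture that is erased in step 5. The step needs cyclisation to beat intermolecular reductive coupling, alkyne oligomerisation and nickel insertion into the vinylcyclopropane, which the rigid cis tether, high dilution, a phosphine instead of a carbene ligand and the protic medium are chosen to secure.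

Step 5
Reactants: 7
Product: 8 triethyl({1,1,4,7-tetramethyl-4-[(triethylsilyl)oxy]-1a,2,3,4,7a,7b-hexahydro-1H-cyclopropa[e]azulen-6-yl}oxy)silane (cross-conjugated silyl dienol ether)
Conditions: LiN(iPr)2 (2.3 equiv), THF, −78 °C; Et3SiCl (2.6 equiv), −78 to 0 °C; used crude, kept at or below 0 °C
Reagents that add atoms: chlorotriethylsilane, CC[Si](Cl)(CC)CC
Why: Kinetic deprotonation of the enone at the α′ CH(CH3) and O-silylation (the tertiary alkoxide is silylated as well) should give one planar enol ether from both C-methyl epimers, and the low temperature guards against 1,5-hydrogen shifts of the cyclopentadiene.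

Step 6
Reactants: 9 2,4-bis(benzyloxy)-6-hydroxybenzaldehyde
Product: 10 3,5-bis(benzyloxy)-2-formylphenyl tert-butyl carbonate
Conditions: Boc2O (1.2 equiv), iPr2NEt, DMAP (5 mol%), THF, rt
Reagents that add atoms: di-tert-butyl dicarbonate, CC(C)(C)OC(=O)OC(=O)OC(C)(C)C
Why: DMAP-catalysed O-acylation of the phenol installs the carbonate that later migrates and leaves, which allows the quinone methide to be generated at low temperature.

Step 7
Reactants: 8; 10; 11 isobutylmagnesium bromide
Product: 14 7-[(1R)-1-(2,4-bis(benzyloxy)-6-hydroxyphenyl)-3-methylbutyl]-4-hydroxy-1,1,4,7-tetramethyl-1,1a,2,3,4,7,7a,7b-octahydro-6H-cyclopropa[e]azulen-6-one, via o-quinone methide 12 (not isolated), via chroman silyl ketal 13 (not isolated)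
Conditions: 10 (2 equiv), 8 (1 equiv), Et2O, −78 °C; iBuMgBr (2 equiv); −78 °C to rt; then 1 M HCl, THF, rt
Reagents that add atoms: aryl carbonate 10, O=Cc1c(OC(=O)OC(C)(C)C)cc(OCc2ccccc2)cc1OCc1ccccc1; isobutylmagnesium bromide 11, CC(C)C[Mg]Br
Why: Grignard addition to the aldehyde, carbonate transfer to the new alkoxide and loss of tert-butyl carbonate should give the E quinone methide, which undergoes an inverse-demand hetero-Diels–Alder reaction with the tetrasubstituted enol ether on the face away from the cyclopropane-bearing ring-fusion bond (sets C3) and in the endo-silyloxy mode (isobutyl cis to methyl on the chroman, sets C1′); the acid work-up opens the silyl ketal to ketone and phenol and removes the tertiary silyl ether.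

Step 8
Reactants: 14
Product: 15 4-hydroxy-1,1,4,7-tetramethyl-7-[(1R)-3-methyl-1-(2,4,6-tris(benzyloxy)phenyl)butyl]-1,1a,2,3,4,7,7a,7b-octahydro-6H-cyclopropa[e]azulen-6-one
Conditions: BnBr, K2CO3, DMF, rt
Reagents that add atoms: benzyl bromide, BrCc1ccccc1
Why: Williamson etherification of the phenol (the tertiary alcohol should not react) blocks retro-Michael loss of the arene and oxidation of the phenol in steps 9 to 11 and lets one hydrogenolysis free all three phenols later.

Step 9
Reactants: 15
Product: 16 4a,5-epoxide of 15 (epoxy ketone; mixture of epoxide faces and carbinol epimers)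
Conditions: 30% H2O2, NaOH, MeOH/THF, 0 °C to rt
Reagents that add atoms: hydrogen peroxide, OO
Why: Weitz–Scheffer nucleophilic epoxidation of the cyclopentenone should occur at the only electron-poor alkene, and its face selectivity is irrelevant because both epoxide carbons lose their stereochemistry in steps 10 to 12.

Step 10
Reactants: 16
Product: 17 1,1,4,7-tetramethyl-7-[(1S)-3-methyl-1-(2,4,6-tris(benzyloxy)phenyl)butyl]-1,1a,2,3,4,7,7a,7b-octahydro-4aH-cyclopropa[e]azulene-4,4a-diol (C5=C6 alkene; diol epimers)
Conditions: N2H4·H2O (3 equiv), AcOH (cat.), MeOH, 0 °C to rt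
Reagents that add atoms: none
Why: Wharton transposition (hydrazone, epoxide opening to an alkenyl diazene, loss of nitrogen) should remove the helper oxygen from the future C4 and place a hydroxyl on the future C1, next to the tertiary carbinol of the tether.

Step 11
Reactants: 17
Product: 18 5-[cis-2,2-dimethyl-3-(3-oxobutyl)cyclopropyl]-4-methyl-4-[(1S)-3-methyl-1-(2,4,6-tris(benzyloxy)phenyl)butyl]cyclopent-2-en-1-one
Conditions: Pb(OAc)4 (1.2 equiv), CH2Cl2, −20 to 0 °C
Reagents that add atoms: none
Why: Criegee glycol cleavage of the ditertiary 1,2-diol (either relative configuration) should open the seven-membered ring and release the C1 ketone and the methyl ketone in one operation, so that all diol epimers converge.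

Step 12
Reactants: 18
Product: 19 2-[cis-2,2-dimethyl-3-(3-oxobutyl)cyclopropyl]-3-methyl-3-[(1S)-3-methyl-1-(2,4,6-trihydroxyphenyl)butyl]cyclopentan-1-one
Conditions: H2 (1 atm), Pd on carbon (Pd/C, 10%), EtOAc/EtOH, rt
Reagents that add atoms: none
Why: Catalytic hydrogenation should saturate the disubstituted enone C=C and hydrogenolyse the three benzyl ethers together, while the unconjugated alkylcyclopropane and the ketones survive and C2 stays trans to the large C3 substituent.

Step 13
Reactants: 19
Product: 20 Macrocarpal N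
Conditions: POCl3 (3 equiv), DMF, EtOAc, 0 °C to rt, under argon; then aq NaOAc, rt
Reagents that add atoms: N,N-dimethylformamide, CN(C)C=O; water, O
Why: Vilsmeier–Haack formylation should take place twice at the two free positions of the phloroglucinol ring, which is far more nucleophilic at this temperature than the enols of the two ketones.

**Compound list**

1 | (+)-2-carene, (1S,6R)-3,7,7-trimethylbicyclo[4.1.0]hept-2-ene | CC1=C[C@H]2[C@@H](CC1)C2(C)C | starting material
2 | (1S,3R)-2,2-dimethyl-3-(3-oxobutyl)cyclopropane-1-carbaldehyde | CC(=O)CC[C@@H]1[C@H](C=O)C1(C)C | intermediate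
3 | ethyl 2-(triphenylphosphoranylidene)propanoate | CCOC(=O)C(C)=P(c1ccccc1)(c1ccccc1)c1ccccc1 | starting material
4 | ethyl (2E)-3-[cis-2,2-dimethyl-3-(3-oxobutyl)cyclopropyl]-2-methylprop-2-enoate | CC(=O)CC[C@@H]1[C@H](/C=C(\C)C(=O)OCC)C1(C)C | intermediate
5 | ethynylmagnesium bromide | C#C[Mg]Br | starting material
6 | ethyl (2E)-3-[cis-3-(3-hydroxy-3-methylpent-4-yn-1-yl)-2,2-dimethylcyclopropyl]-2-methylprop-2-enoate, carbinol epimers | CC(O)(C#C)CC[C@@H]1[C@H](/C=C(\C)C(=O)OCC)C1(C)C | intermediate
7 | 4-hydroxy-1,1,4,7-tetramethyl-1,1a,2,3,4,7,7a,7b-octahydro-6H-cyclopropa[e]azulen-6-one, epimers at C4 and C7 | CC1(O)CC[C@@H]2[C@H]([C@@H]3C(C)C(=O)C=C13)C2(C)C | intermediate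
8 | triethyl({1,1,4,7-tetramethyl-4-[(triethylsilyl)oxy]-1a,2,3,4,7a,7b-hexahydro-1H-cyclopropa[e]azulen-6-yl}oxy)silane | CC1(O[Si](CC)(CC)CC)CC[C@@H]2[C@H]([C@@H]3C(C)=C(O[Si](CC)(CC)CC)C=C13)C2(C)C | intermediate
9 | 2,4-bis(benzyloxy)-6-hydroxybenzaldehyde | O=Cc1c(O)cc(OCc2ccccc2)cc1OCc1ccccc1 | starting material
10 | 3,5-bis(benzyloxy)-2-formylphenyl tert-butyl carbonate | O=Cc1c(OC(=O)OC(C)(C)C)cc(OCc2ccccc2)cc1OCc1ccccc1 | intermediate
11 | isobutylmagnesium bromide | CC(C)C[Mg]Br | starting material
12 | (6E)-3,5-bis(benzyloxy)-6-(3-methylbutylidene)cyclohexa-2,4-dien-1-one (o-quinone methide, not isolated) | CC(C)C/C=C1/C(=O)C=C(OCc2ccccc2)C=C1OCc1ccccc1 | intermediate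
13 | chroman silyl ketal, endo [4+2] adduct of 12 across the enol ether C=C of 8 (not isolated) | CC1(O[Si](CC)(CC)CC)CC[C@@H]2[C@H]([C@@H]3[C@@]4(C)[C@H](CC(C)C)c5c(cc(OCc6ccccc6)cc5OCc5ccccc5)O[C@@]4(O[Si](CC)(CC)CC)C=C13)C2(C)C | intermediate
14 | 7-[(1R)-1-(2,4-bis(benzyloxy)-6-hydroxyphenyl)-3-methylbutyl]-4-hydroxy-1,1,4,7-tetramethyl-1,1a,2,3,4,7,7a,7b-octahydro-6H-cyclopropa[e]azulen-6-one, carbinol epimers | CC1(O)CC[C@@H]2[C@H]([C@@H]3[C@@](C)([C@H](CC(C)C)c4c(O)cc(OCc5ccccc5)cc4OCc4ccccc4)C(=O)C=C13)C2(C)C | intermediate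
15 | 4-hydroxy-1,1,4,7-tetramethyl-7-[(1R)-3-methyl-1-(2,4,6-tris(benzyloxy)phenyl)butyl]-1,1a,2,3,4,7,7a,7b-octahydro-6H-cyclopropa[e]azulen-6-one, carbinol epimers | CC1(O)CC[C@@H]2[C@H]([C@@H]3[C@@](C)([C@H](CC(C)C)c4c(OCc5ccccc5)cc(OCc5ccccc5)cc4OCc4ccccc4)C(=O)C=C13)C2(C)C | intermediate
16 | 4a,5-epoxide of 15 (epoxy ketone, epimer mixture) | CC1(O)CC[C@@H]2[C@H]([C@@H]3[C@@](C)([C@H](CC(C)C)c4c(OCc5ccccc5)cc(OCc5ccccc5)cc4OCc4ccccc4)C(=O)C4OC134)C2(C)C | intermediate
17 | 1,1,4,7-tetramethyl-7-[(1S)-3-methyl-1-(2,4,6-tris(benzyloxy)phenyl)butyl]-1,1a,2,3,4,7,7a,7b-octahydro-4aH-cyclopropa[e]azulene-4,4a-diol, diol epimers | CC1(O)CC[C@@H]2[C@H]([C@@H]3[C@@](C)([C@H](CC(C)C)c4c(OCc5ccccc5)cc(OCc5ccccc5)cc4OCc4ccccc4)C=CC13O)C2(C)C | intermediate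
18 | 5-[cis-2,2-dimethyl-3-(3-oxobutyl)cyclopropyl]-4-methyl-4-[(1S)-3-methyl-1-(2,4,6-tris(benzyloxy)phenyl)butyl]cyclopent-2-en-1-one | CC(=O)CC[C@@H]1[C@H]([C@H]2C(=O)C=C[C@]2(C)[C@H](CC(C)C)c2c(OCc3ccccc3)cc(OCc3ccccc3)cc2OCc2ccccc2)C1(C)C | intermediate
19 | 2-[cis-2,2-dimethyl-3-(3-oxobutyl)cyclopropyl]-3-methyl-3-[(1S)-3-methyl-1-(2,4,6-trihydroxyphenyl)butyl]cyclopentan-1-one | CC(=O)CC[C@@H]1[C@H]([C@H]2C(=O)CC[C@]2(C)[C@H](CC(C)C)c2c(O)cc(O)cc2O)C1(C)C | intermediate
20 | Macrocarpal N | CC(=O)CC[C@@H]1[C@H]([C@H]2C(=O)CC[C@]2(C)[C@H](CC(C)C)c2c(O)c(C=O)c(O)c(C=O)c2O)C1(C)C | target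

**Step count and risks**

Total steps: 13. Longest linear sequence: 12 steps (steps 1 to 5 and 7 to 13, from (+)-2-carene).

Step 4. What may go wrong: closure of the seven-membered metallacycle is slow, so that alkyne oligomerisation, intermolecular reductive coupling or protonation of the alkenylnickel before acyl substitution takes over.

Step 7. What may go wrong: loss of endo or facial control, or E/Z scrambling of the quinone methide beside the flanking benzyloxy group, which would give the wrong C1′ epimer; retro-Michael loss of the arene on work-up. The fallback sets out from 8 (with 10) and comes back at 14; it inverts the order in which the two bonds at C1′ are made. MeLi (THF, 0 °C) converts 8 into the lithium dienolate F1, which adds at −78 °C to aldehyde 10 from the same open face (aldol, sets C3). The aldolate takes over the carbonate group and loses tert-butyl carbonate on warming to give the terpenoid-substituted o-quinone methide F2. iBuMgBr with CuBr·SMe2 (10 mol%) then adds 1,4 to F2, with C1′ now set by the adjacent quaternary carbon, and the HCl work-up gives 14.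

Step 10. What may go wrong: hydrazone formation at the carbonyl flanked by the quaternary carbon is too slow, and hydrazine opens the epoxide instead. The fallback sets out from 16 and comes back at 17. NaBH4 (MeOH, 0 °C) gives the epoxy alcohol F3 (6-hydroxy analogue of 16). 1,1′-Thiocarbonyldiimidazole (DMAP, toluene, 80 °C) gives the imidazolylthiocarbonate F4. Bu3SnH/AIBN (benzene, 80 °C, high stannane concentration) generates the secondary radical, the neighbouring epoxide opens at its C–O bond, and reduction of the alkoxy radical gives the transposed allylic alcohol 17.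

**Further compounds**

F1 | step 7 | lithium dienolate of 7 carrying the tertiary triethylsilyl ether | CC1(O[Si](CC)(CC)CC)CC[C@@H]2[C@H]([C@@H]3C(C)=C(O[Li])C=C13)C2(C)C
F2 | step 7 | 7-{[2,4-bis(benzyloxy)-6-oxocyclohexa-2,4-dien-1-ylidene]methyl}-1,1,4,7-tetramethyl-4-[(triethylsilyl)oxy]-1,1a,2,3,4,7,7a,7b-octahydro-6H-cyclopropa[e]azulen-6-one | CC1(O[Si](CC)(CC)CC)CC[C@@H]2[C@H]([C@@H]3[C@@](C)(C=C4C(=O)C=C(OCc5ccccc5)C=C4OCc4ccccc4)C(=O)C=C13)C2(C)C
F3 | step 10 | epoxy alcohol, 6-hydroxy analogue of 16 | CC1(O)CC[C@@H]2[C@H]([C@@H]3[C@@](C)([C@H](CC(C)C)c4c(OCc5ccccc5)cc(OCc5ccccc5)cc4OCc4ccccc4)C(O)C4OC134)C2(C)C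
F4 | step 10 | O-(epoxy alcohol F3) 1H-imidazole-1-carbothioate | CC1(O)CC[C@@H]2[C@H]([C@@H]3[C@@](C)([C@H](CC(C)C)c4c(OCc5ccccc5)cc(OCc5ccccc5)cc4OCc4ccccc4)C(OC(=S)n4ccnc4)C4OC134)C2(C)C
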